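The target is cut at C1–C13′ of its norbornene core (bicycle C1–C2–C3–C4=C5 with the C13′–C11′ bridge). That bond is formed last by a 1,2-shift: the exo-epoxide of an isomeric fulvene/α-methylene-lactone Diels–Alder adduct, in which C13′ sits on C5 and C4 carries an exocyclic methylene, is opened by a Lewis acid at C1; C13′ migrates from C5 to C1 and a silane reduces the resulting C5–C4–C15 allyl cation at C15. One operation thus redraws the bicycle, makes quaternary C1, places the C2 oxygen syn to the new C4=C5 alkene (the 2-exo,7-syn relationship of a rearranged norbornyl system, the feature exploited) and creates the C15 methyl.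

Key step: step 25

Remark: unprimed locants are guaiane atoms and primed ones eudesmane atoms; the silyl ketene thioacetal of step 5 and the Reformatsky reagent of step 18 are taken as reagents made in one flask from S-ethyl ethanethioate (LiN(i-Pr)2, TBSCl) and from ethyl bromoacetate (Zn).

**Guaiane half (steps 1–12)**

Step 1
Reactants: 1 (R)-epichlorohydrin
Product: 2 (R)-1-chloropent-4-en-2-ol
Conditions: CH2=CHMgBr, CuI (10 mol%), THF, −40 → −20 °C
Reagents that add atoms: vinylmagnesium bromide, C=C[Mg]Br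
Why: Copper-catalysed Grignard opening of the epoxide at its CH2 carbon (SN2) leaves the carbinol centre, the future C8, untouched, and chloride is not displaced at this temperature.

Step 2
Reactants: 2 (R)-1-chloropent-4-en-2-ol
Product: 3 (R)-2-(prop-2-en-1-yl)oxirane
Conditions: KOH (powder), Et2O, 0 → 23 °C
Reagents that add atoms: none
Why: Intramolecular Williamson etherification (alkoxide displaces the primary chloride) should close the new epoxide without breaking a bond to the stereocentre.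

Step 3
Reactants: 3 (R)-2-(prop-2-en-1-yl)oxirane
Product: 5 (5R)-3-(phenylsulfanyl)-5-(prop-2-en-1-yl)oxolan-2-one (C3 epimers), via hydroxy acid 4 (not isolated)
Conditions: PhSCH2CO2H, LiN(i-Pr)2 (2.1 equiv), THF, −78 → 0 °C; then 3, 0 → 23 °C; then TsOH·H2O (cat.), PhH, 80 °C
Reagents that add atoms: (phenylsulfanyl)acetic acid, OC(=O)CSc1ccccc1
Why: The carboxylic acid dianion opens the terminal epoxide at CH2 (SN2) and the γ-hydroxy acid lactonises under acid catalysis, so C8 keeps its configuration.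

Step 4
Reactants: 5 (5R)-3-(phenylsulfanyl)-5-(prop-2-en-1-yl)oxolan-2-one
Product: 7 (R)-5-(prop-2-en-1-yl)furan-2(5H)-one, via sulfoxide 6 (not isolated)
Conditions: NaIO4, MeOH/H2O, 0 °C; then PhMe, CaCO3, 110 °C
Reagents that add atoms: none
Why: Sulfide-to-sulfoxide oxidation followed by thermal syn-elimination of the sulfoxide toward the only β-hydrogens (C7) should give the butenolide without touching the allyl group.

Step 5
Reactants: 7 (R)-5-(prop-2-en-1-yl)furan-2(5H)-one
Product: 9 S-ethyl 2-[(2R,3R)-5-oxo-2-(prop-2-en-1-yl)oxolan-3-yl]ethanethioate, via silyl ketene acetal 8 (not isolated)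
Conditions: CH2=C(OTBS)SEt (1.5 equiv), TBSOTf (10 mol%), CH2Cl2, −78 °C; then 1 M HCl, THF
Reagents that add atoms: 1-(tert-butyldimethylsilyloxy)-1-(ethylsulfanyl)ethene, C=C(O[Si](C)(C)C(C)(C)C)SCC
Why: Mukaiyama–Michael addition, in which the nucleophile enters C7 anti to the C8 allyl group of the butenolide and so sets the trans C7/C8 lactone.

Step 6
Reactants: 9 S-ethyl 2-[(2R,3R)-5-oxo-2-(prop-2-en-1-yl)oxolan-3-yl]ethanethioate
Product: 10 (4S,5R)-4-(2-oxobut-3-en-1-yl)-5-(prop-2-en-1-yl)oxolan-2-one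
Conditions: Bu3SnCH=CH2, Pd2(dba)3 (2.5 mol%), P(2-furyl)3, CuO2PPh2 (1.2 equiv), THF, 50 °C
Reagents that add atoms: tributyl(vinyl)stannane, C=C[Sn](CCCC)(CCCC)CCCC
Why: Liebeskind–Srogl-type thioester–stannane ketone synthesis (palladium catalysis, copper diphenylphosphinate as thiolate scavenger) should convert only the thioester into the vinyl ketone, the lactone being inert and no stereocentre involved.

Step 7
Reactants: 10 (4S,5R)-4-(2-oxobut-3-en-1-yl)-5-(prop-2-en-1-yl)oxolan-2-one
Product: 11 (3aS,8aR)-3a,4,8,8a-tetrahydro-2H-cyclohepta[b]furan-2,5(3H)-dione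
Conditions: second-generation Grubbs catalyst (H2IMes)(PCy3)Cl2Ru=CHPh (5 mol%), CH2Cl2 (5 mM), 40 °C
Reagents that add atoms: none
Why: Ring-closing metathesis of the vinyl ketone with the allyl group should close the seven-membered enone (C1=C10) on the trans lactone, driven by loss of ethene.

Step 8
Reactants: 11 (3aS,8aR)-3a,4,8,8a-tetrahydro-2H-cyclohepta[b]furan-2,5(3H)-dione
Product: 13 (3aS,7R,8aR)-7-methyl-2-oxo-3,3a,4,7,8,8a-hexahydro-2H-cyclohepta[b]furan-5-yl trifluoromethanesulfonate, via zinc enolate 12 (not isolated)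
Conditions: Me2Zn (1.5 equiv), Cu(OTf)2 (2 mol%), binaphthol-derived bis(1-phenylethyl)amine phosphoramidite (4 mol%), PhMe, −30 °C; then Tf2O, 0 °C
Reagents that add atoms: dimethylzinc, C[Zn]C; trifluoromethanesulfonic anhydride, O=S(=O)(OS(=O)(=O)C(F)(F)F)C(F)(F)F
Why: Copper-catalysed asymmetric conjugate addition, with the ligand enantiomer chosen so that methyl adds to the C10 face anti to C8–O (10R), followed by O-triflation of the regiodefined zinc enolate (C5=C1), a tandem conjugate addition–enolate trapping.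

Step 9
Reactants: 13 (3aS,7R,8aR)-7-methyl-2-oxo-3,3a,4,7,8,8a-hexahydro-2H-cyclohepta[b]furan-5-yl trifluoromethanesulfonate
Product: 14 (3aS,7R,8aR)-7-methyl-5-(prop-2-enoyl)-3,3a,4,7,8,8a-hexahydro-2H-cyclohepta[b]furan-2-one
Conditions: CO (1 atm), Bu3SnCH=CH2, Pd(PPh3)4 (5 mol%), LiCl (3 equiv), THF, 55 °C
Reagents that add atoms: carbon monoxide, [C-]#[O+]; tributyl(vinyl)stannane, C=C[Sn](CCCC)(CCCC)CCCC
Why: Carbonylative Stille coupling of the enol triflate with the vinylstannane should give the cross-conjugated divinyl ketone with all stereocentres untouched.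

Step 10
Reactants: 14 (3aS,7R,8aR)-7-methyl-5-(prop-2-enoyl)-3,3a,4,7,8,8a-hexahydro-2H-cyclohepta[b]furan-2-one
Product: 15 (7S,8R,10R)-4-oxo-13,15-dinorguai-1(5)-en-12,8-olide
Conditions: BF3·OEt2 (1.5 equiv), CH2Cl2, 0 → 23 °C
Reagents that add atoms: none
Why: Nazarov cyclisation (conrotatory 4π closure forming C1–C2, then loss of H1 from the oxyallyl cation) should give the more substituted C1=C5 enone, which erases the C1 centre made in the closure while C10 lies outside the cation.

Step 11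
Reactants: 15 (7S,8R,10R)-4-oxo-13,15-dinorguai-1(5)-en-12,8-olide
Product: 16 (7S,8R,10R)-3-hydroxy-4-oxo-13,15-dinorguai-1(5)-en-12,8-olide (C3 epimers)
Conditions: KN(SiMe3)2 (1.05 equiv), THF, −78 °C; then 2-(benzenesulfonyl)-3-phenyloxaziridine, −78 °C
Reagents that add atoms: 2-(benzenesulfonyl)-3-phenyloxaziridine, O=S(=O)(c1ccccc1)N1OC1c1ccccc1
Why: Kinetic deprotonation at the only α′ position (C3) and Davis hydroxylation of the potassium enolate should install the oxygen needed for the fulvene, the new C3 centre being lost in step 23 and the γ-position C10 not being enolised under kinetic conditions.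

Step 12
Reactants: 16 (7S,8R,10R)-3-hydroxy-4-oxo-13,15-dinorguai-1(5)-en-12,8-olide
Product: 17 (7S,8R,10R)-3-hydroxy-13-norguaia-1(5),4(15)-dien-12,8-olide (C3 epimers)
Conditions: Zn, CH2Br2, TiCl4, THF/CH2Cl2, 0 → 23 °C
Reagents that add atoms: dibromomethane, BrCBr
Why: Takai–Lombardo methylenation, a non-basic zinc–titanium methylene transfer, should convert the ketone but neither the lactone nor the free alcohol, and cannot epimerise C10 through a dienolate.

**Eudesmane half (steps 13–22)**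

Step 13
Reactants: 18 (S)-8a-methyl-3,4,8,8a-tetrahydronaphthalene-1,6(2H,7H)-dione
Product: 19 (S)-8a-methyl-4-methylidene-3,4,8,8a-tetrahydronaphthalene-1,6(2H,7H)-dione
Conditions: CH2(OEt)2, POCl3, NaOAc, CHCl3, 65 °C
Reagents that add atoms: diethoxymethane, CCOCOCC
Why: Direct γ-methylenation of the enone through its dienol ether (attack of an alkoxymethyl cation at the γ-carbon, then loss of ethanol) is the known one-step route to 6-methylene-3-oxo-4-ene steroids and tolerates an isolated ketone next to a quaternary carbon.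

Step 14
Reactants: 19 (S)-8a-methyl-4-methylidene-3,4,8,8a-tetrahydronaphthalene-1,6(2H,7H)-dione
Product: 20 (4R,8aS)-4,8a-dimethyl-3,4,8,8a-tetrahydronaphthalene-1,6(2H,7H)-dione
Conditions: H2 (1 atm), RhCl(PPh3)3 (5 mol%), PhH, 23 °C
Reagents that add atoms: none
Why: Homogeneous hydrogenation with Wilkinson's catalyst should reduce only the 1,1-disubstituted exocyclic alkene, hydrogen arriving on the face opposite the angular methyl so that the new C4′ methyl is cis to it.

Step 15
Reactants: 20 (4R,8aS)-4,8a-dimethyl-3,4,8,8a-tetrahydronaphthalene-1,6(2H,7H)-dione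
Product: 21 (4aS,5S,8R)-5-hydroxy-4a,8-dimethyl-4,4a,5,6,7,8-hexahydronaphthalen-2(3H)-one
Conditions: NaBH4 (0.3 equiv), EtOH, −10 °C
Reagents that add atoms: none
Why: Chemoselective borohydride reduction of the saturated ketone beside the enone, with hydride arriving anti to the angular methyl, should give the C1′ alcohol cis to that methyl, as known for the parent dione.

Step 16
Reactants: 21 (4aS,5S,8R)-5-hydroxy-4a,8-dimethyl-4,4a,5,6,7,8-hexahydronaphthalen-2(3H)-one
Product: 22 (4aS,5S,8R)-5-(tert-butyldimethylsilyloxy)-4a,8-dimethyl-4,4a,5,6,7,8-hexahydronaphthalen-2(3H)-one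
Conditions: TBSCl, imidazole, DMF, 40 °C
Reagents that add atoms: tert-butyldimethylsilyl chloride, CC(C)(C)[Si](C)(C)Cl
Why: Imidazole-mediated O-silylation of the secondary alcohol affects no stereocentre and is too weakly basic to enolise the enone toward C4′.

Step 17
Reactants: 22 (4aS,5S,8R)-5-(tert-butyldimethylsilyloxy)-4a,8-dimethyl-4,4a,5,6,7,8-hexahydronaphthalen-2(3H)-one
Product: 23 (4aS,5S,8R)-5-(tert-butyldimethylsilyloxy)-4a,8-dimethyl-4,4a,5,6,7,8-hexahydronaphthalen-2-yl trifluoromethanesulfonate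
Conditions: LiN(i-Pr)2 (1.1 equiv), THF, −78 °C; then PhNTf2, −78 → 0 °C
Reagents that add atoms: N-phenylbis(trifluoromethanesulfonimide), O=S(=O)(N(c1ccccc1)S(=O)(=O)C(F)(F)F)C(F)(F)F
Why: Kinetic α′ deprotonation (C8′) gives the cross-conjugated enolate, which is trapped on oxygen as the enol triflate, γ-deprotonation at C4′ not competing at −78 °C.

Step 18
Reactants: 23 (4aS,5S,8R)-5-(tert-butyldimethylsilyloxy)-4a,8-dimethyl-4,4a,5,6,7,8-hexahydronaphthalen-2-yl trifluoromethanesulfonate
Product: 24 ethyl (1S,4R,10S)-1-(tert-butyldimethylsilyloxy)-13-noreudesma-5,7-dien-12-oate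
Conditions: BrZnCH2CO2Et, Pd(PPh3)4 (5 mol%), THF, 60 °C
Reagents that add atoms: (2-ethoxy-2-oxoethyl)zinc bromide, CCOC(=O)C[Zn]Br
Why: Negishi-type coupling of the enol triflate with a Reformatsky reagent should form the C7′–C11′ bond at sp2 carbon without creating a stereocentre.

Step 19
Reactants: 24 ethyl (1S,4R,10S)-1-(tert-butyldimethylsilyloxy)-13-noreudesma-5,7-dien-12-oate
Product: 25 ethyl (1S,4R,7R,8R,10S)-1-(tert-butyldimethylsilyloxy)-8-hydroxy-13-noreudesm-5-en-12-oate
Conditions: BH3·THF (1.1 equiv), THF, 0 °C; then NaOH, H2O2, 0 °C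
Reagents that add atoms: hydrogen peroxide, OO
Why: Hydroboration–oxidation of the less hindered C7′=C8′ bond (boron to the CH terminus C8′) from the face opposite the angular methyl adds H7′ and the C8′ oxygen syn, which puts the acetate arm on C7′ cis to the angular methyl as required and leaves a C8′ alcohol to be inverted in steps 20 and 21.

Step 20
Reactants: 25 ethyl (1S,4R,7R,8R,10S)-1-(tert-butyldimethylsilyloxy)-8-hydroxy-13-noreudesm-5-en-12-oate
Product: 26 ethyl (1S,4R,7R,10S)-1-(tert-butyldimethylsilyloxy)-8-oxo-13-noreudesm-5-en-12-oate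
Conditions: Dess–Martin periodinane, NaHCO3, CH2Cl2, 0 → 23 °C
Reagents that add atoms: none
Why: Buffered Dess–Martin oxidation of the secondary alcohol is non-enolising, so the β,γ-alkene stays out of conjugation and C7′ is kept.

Step 21
Reactants: 26 ethyl (1S,4R,7R,10S)-1-(tert-butyldimethylsilyloxy)-8-oxo-13-noreudesm-5-en-12-oate
Product: 28 (1S,4R,7R,8S,10S)-1-(tert-butyldimethylsilyloxy)-13-noreudesm-5-en-12,8-olide, via hydroxy ester 27 (not isolated)
Conditions: Li[HB(s-Bu)3], THF, −78 → 0 °C; then 1 M HCl, 23 °C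
Reagents that add atoms: none
Why: The bulky hydride attacks the C8′ ketone opposite the 1,3-related axial angular methyl, giving the axial alkoxide cis to the C7′ side chain, which closes the cis-fused γ-lactone with loss of ethanol, the classical entry to 8,12-cis eudesmanolides.

Step 22
Reactants: 28 (1S,4R,7R,8S,10S)-1-(tert-butyldimethylsilyloxy)-13-noreudesm-5-en-12,8-olide
Product: 31 (1S,4R,7S,8S,10S)-1-(tert-butyldimethylsilyloxy)eudesma-5,11(13)-dien-12,8-olide, via Mannich base 29 (not isolated), via methiodide 30 (not isolated)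
Conditions: LiN(i-Pr)2 (1.2 equiv), THF, −78 °C; CH2=NMe2+ I−, −78 → 23 °C; aqueous work-up; then MeI, MeOH, 23 °C; then NaHCO3 (aq), CH2Cl2
Reagents that add atoms: dimethylmethyleneiminium iodide, C=[N+](C)C.[I-]
Why: Mannich reaction of the lactone enolate with Eschenmoser's salt, N-quaternisation and elimination of trimethylamine is the standard α-methylenation of γ-lactones and turns C11′ into an sp2 centre.

**Union, key step and endgame (steps 23–28)**

Step 23
Reactants: 17 (7S,8R,10R)-3-hydroxy-13-norguaia-1(5),4(15)-dien-12,8-olide and 31 (1S,4R,7S,8S,10S)-1-(tert-butyldimethylsilyloxy)eudesma-5,11(13)-dien-12,8-olide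
Product: 34 fulvene Diels–Alder adduct (7-methylenenorbornene with C5–C13′ and C3–C11′ bonds and the C12′ carbonyl exo), via sulfamate ester 32 (not isolated), via fulvene 33 (not isolated)
Conditions: 17 (1.5 equiv), 31 (1.0 equiv), MeO2CN(−)SO2N(+)Et3 (Burgess reagent, 1.6 equiv), BHT (cat.), PhMe (0.5 M), 23 → 70 °C
Reagents that add atoms: none
Why: Burgess dehydration (syn-elimination of the C3 sulfamate with a C2 hydrogen) should release the fulvene in the presence of the dienophile, and a thermal Diels–Alder reaction across C3/C5 should follow in which the CH2 terminus C13′ bonds to substituted C5 and quaternary C11′ to C3–H (no vicinal quaternary centres), the s-cis-locked α-methylene lactone reacts exo, the fulvene is attacked on the face opposite the C10 methyl and the C7–C11 bond, and the dienophile on the convex face of its cis-fused lactone (syn to H7′ and H8′), which together set C3, C5 and C11′.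

Step 24
Reactants: 34 fulvene Diels–Alder adduct
Product: 35 exo-1,2-epoxide of adduct 34
Conditions: mCPBA (1.05 equiv), NaHCO3, CH2Cl2, −20 → 0 °C
Reagents that add atoms: 3-chloroperoxybenzoic acid, OOC(=O)c1cccc(Cl)c1
Why: Prilezhaev epoxidation should take the strained trisubstituted norbornene alkene C1=C2 on its exo face (syn to the C4 bridge, the endo face being covered by the eudesmane unit on C11′) in preference to the hindered C5′=C6′ and the 1,1-disubstituted C4=C15 alkenes, which fixes the C2 oxygen.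

Step 25
Reactants: 35 exo-1,2-epoxide of adduct 34
Product: 36 1′-O-tert-butyldimethylsilyl-2-O-deacetyl-13-nor derivative of the target
Conditions: BF3·OEt2 (2.0 equiv), Et3SiH (5 equiv), CH2Cl2, −78 → −40 °C; aq. NaHCO3
Reagents that add atoms: none
Why: Proposed new method: BF3 should ionise the exo epoxide at tertiary C1 with assistance from the antiperiplanar C5–C13′ σ-bond, so that C13′ shifts suprafacially from C5 to C1 and the charge arrives at C5 as the C5–C4–C15 allyl cation, which Et3SiH reduces at the open primary C15 terminus to leave the tetrasubstituted C4=C5 alkene and the C15 methyl; the closest known reaction types are the acid-induced Wagner–Meerwein rearrangement of norbornene exo-epoxides to 7-syn-hydroxy-2-exo-substituted norbornanes and the silane (ionic) reduction of carbocations generated with BF3·OEt2. The five-membered ring C1–C13′–C11′–C3–C2 is closed by this 1,2-alkyl shift and not by a cyclisation, the C4-bridged bicycle becoming the C2-bridged one. C1 is set by entry of C13′ anti to the departing oxygen (inversion), and C2 keeps the exo oxygen from step 24, which therefore ends syn to C4=C5. The step needs C1–O rather than C2–O cleavage (tertiary against secondary carbon), migration of C13′ rather than C4 (only the C5–C13′ bond is antiperiplanar to an exo C–O bond) and hydride delivery at C15 rather than C5 (C5 is fully substituted and screened by the C2–O–BF3 group on one face and the endo C12′ carbonyl on the other). Direct hydride capture at C1 before the shift would have to come from the blocked endo face, and excess silane at low temperature should outrun proton loss from the allyl cation. The 13-nor lactone carries no Michael acceptor and the hindered silyl ether should survive BF3·OEt2 at this temperature.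

Step 26
Reactants: 36 1′-O-tert-butyldimethylsilyl-2-O-deacetyl-13-nor derivative of the target
Product: 39 1′-O-tert-butyldimethylsilyl-2-O-deacetyl derivative of the target, via Mannich base 37 (not isolated), via methiodide 38 (not isolated)
Conditions: LiN(SiMe3)2 (2.5 equiv), THF, −78 °C; CH2=NMe2+ I− (3 equiv), −78 → 0 °C; aqueous NH4Cl work-up; then MeI, MeOH/CH2Cl2, 23 °C; then NaHCO3 (aq)
Reagents that add atoms: dimethylmethyleneiminium iodide, C=[N+](C)C.[I-]
Why: Mannich α-methylenation as in step 22 should act only on the guaiane lactone, since C11′ of the spiro lactone is quaternary and the C2 alcohol is carried as its lithium alkoxide (any O-aminomethyl ether is hydrolysed on work-up).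

Step 27
Reactants: 39 1′-O-tert-butyldimethylsilyl-2-O-deacetyl derivative of the target
Product: 40 1′-O-tert-butyldimethylsilyl ether of the target
Conditions: Ac2O, DMAP, pyridine, CH2Cl2, 23 → 40 °C
Reagents that add atoms: acetic anhydride, CC(=O)OC(C)=O
Why: DMAP-catalysed O-acylation of the hindered secondary C2 alcohol retains the C2 configuration, the only other hydroxyl (C1′) being silylated.

Step 28
Reactants: 40 1′-O-tert-butyldimethylsilyl ether of the target
Product: 41 target
Conditions: HF·pyridine, THF/pyridine, 0 → 23 °C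
Reagents that add atoms: none
Why: Buffered fluoride cleavage of the Si–O bond should free the C1′ alcohol while sparing the acetate, both lactones and the Michael-accepting α-methylene lactone.

**Compound list**

1 | (R)-epichlorohydrin | ClC[C@H]1CO1 | starting material
2 | (R)-1-chloropent-4-en-2-ol | ClC[C@H](O)CC=C | intermediate
3 | (R)-2-(prop-2-en-1-yl)oxirane | C=CC[C@@H]1CO1 | intermediate
4 | (4R)-4-hydroxy-2-(phenylsulfanyl)hept-6-enoic acid, C2 epimers (hydroxy acid) | OC(=O)C(Sc1ccccc1)C[C@H](O)CC=C | intermediate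
5 | (5R)-3-(phenylsulfanyl)-5-(prop-2-en-1-yl)oxolan-2-one, C3 epimers | C=CC[C@@H]1CC(Sc2ccccc2)C(=O)O1 | intermediate
6 | (5R)-3-(benzenesulfinyl)-5-(prop-2-en-1-yl)oxolan-2-one (sulfoxide) | C=CC[C@@H]1CC(S(=O)c2ccccc2)C(=O)O1 | intermediate
7 | (R)-5-(prop-2-en-1-yl)furan-2(5H)-one | C=CC[C@@H]1C=CC(=O)O1 | intermediate
8 | silyl ketene acetal of lactone 9 (2-silyloxy-4,5-dihydrofuran) | CCSC(=O)C[C@H]1C=C(O[Si](C)(C)C(C)(C)C)O[C@@H]1CC=C | intermediate
9 | S-ethyl 2-[(2R,3R)-5-oxo-2-(prop-2-en-1-yl)oxolan-3-yl]ethanethioate (trans) | CCSC(=O)C[C@H]1CC(=O)O[C@@H]1CC=C | intermediate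
10 | (4S,5R)-4-(2-oxobut-3-en-1-yl)-5-(prop-2-en-1-yl)oxolan-2-one | C=CC(=O)C[C@H]1CC(=O)O[C@@H]1CC=C | intermediate
11 | (3aS,8aR)-3a,4,8,8a-tetrahydro-2H-cyclohepta[b]furan-2,5(3H)-dione (trans-fused) | O=C1C=CC[C@H]2OC(=O)C[C@@H]2C1 | intermediate
12 | methylzinc enolate of the 7-methyl ketone (zinc enolate) | C[C@@H]1C[C@H]2OC(=O)C[C@@H]2CC(O[Zn]C)=C1 | intermediate
13 | (3aS,7R,8aR)-7-methyl-2-oxo-3,3a,4,7,8,8a-hexahydro-2H-cyclohepta[b]furan-5-yl trifluoromethanesulfonate | C[C@@H]1C[C@H]2OC(=O)C[C@@H]2CC(OS(=O)(=O)C(F)(F)F)=C1 | intermediate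
14 | (3aS,7R,8aR)-7-methyl-5-(prop-2-enoyl)-3,3a,4,7,8,8a-hexahydro-2H-cyclohepta[b]furan-2-one | C=CC(=O)C1=C[C@H](C)C[C@H]2OC(=O)C[C@@H]2C1 | intermediate
15 | (7S,8R,10R)-4-oxo-13,15-dinorguai-1(5)-en-12,8-olide | O=C1CCC2=C1C[C@H]3CC(=O)O[C@@H]3C[C@H]2C | intermediate
16 | (7S,8R,10R)-3-hydroxy-4-oxo-13,15-dinorguai-1(5)-en-12,8-olide, C3 epimers | O=C1C(O)CC2=C1C[C@H]3CC(=O)O[C@@H]3C[C@H]2C | intermediate
17 | (7S,8R,10R)-3-hydroxy-13-norguaia-1(5),4(15)-dien-12,8-olide, C3 epimers | C=C1C(O)CC2=C1C[C@H]3CC(=O)O[C@@H]3C[C@H]2C | intermediate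
18 | (S)-8a-methyl-3,4,8,8a-tetrahydronaphthalene-1,6(2H,7H)-dione | C[C@]12CCC(=O)C=C1CCCC2=O | starting material
19 | (S)-8a-methyl-4-methylidene-3,4,8,8a-tetrahydronaphthalene-1,6(2H,7H)-dione | C[C@]12CCC(=O)C=C1C(=C)CCC2=O | intermediate
20 | (4R,8aS)-4,8a-dimethyl-3,4,8,8a-tetrahydronaphthalene-1,6(2H,7H)-dione | C[C@]12CCC(=O)C=C1[C@H](C)CCC2=O | intermediate
21 | (4aS,5S,8R)-5-hydroxy-4a,8-dimethyl-4,4a,5,6,7,8-hexahydronaphthalen-2(3H)-one | C[C@]12CCC(=O)C=C1[C@H](C)CC[C@@H]2O | intermediate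
22 | (4aS,5S,8R)-5-(tert-butyldimethylsilyloxy)-4a,8-dimethyl-4,4a,5,6,7,8-hexahydronaphthalen-2(3H)-one | C[C@]12CCC(=O)C=C1[C@H](C)CC[C@@H]2O[Si](C)(C)C(C)(C)C | intermediate
23 | (4aS,5S,8R)-5-(tert-butyldimethylsilyloxy)-4a,8-dimethyl-4,4a,5,6,7,8-hexahydronaphthalen-2-yl trifluoromethanesulfonate | C[C@]12CC=C(OS(=O)(=O)C(F)(F)F)C=C1[C@H](C)CC[C@@H]2O[Si](C)(C)C(C)(C)C | intermediate
24 | ethyl (1S,4R,10S)-1-(tert-butyldimethylsilyloxy)-13-noreudesma-5,7-dien-12-oate | C[C@]12CC=C(CC(=O)OCC)C=C1[C@H](C)CC[C@@H]2O[Si](C)(C)C(C)(C)C | intermediate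
25 | ethyl (1S,4R,7R,8R,10S)-1-(tert-butyldimethylsilyloxy)-8-hydroxy-13-noreudesm-5-en-12-oate (C8′–OH trans to the C7′ arm) | C[C@]12C[C@@H](O)[C@H](CC(=O)OCC)C=C1[C@H](C)CC[C@@H]2O[Si](C)(C)C(C)(C)C | intermediate
26 | ethyl (1S,4R,7R,10S)-1-(tert-butyldimethylsilyloxy)-8-oxo-13-noreudesm-5-en-12-oate | C[C@]12CC(=O)[C@H](CC(=O)OCC)C=C1[C@H](C)CC[C@@H]2O[Si](C)(C)C(C)(C)C | intermediate
27 | ethyl (1S,4R,7R,8S,10S)-1-(tert-butyldimethylsilyloxy)-8-hydroxy-13-noreudesm-5-en-12-oate (C8′–OH cis to the C7′ arm; hydroxy ester) | C[C@]12C[C@H](O)[C@H](CC(=O)OCC)C=C1[C@H](C)CC[C@@H]2O[Si](C)(C)C(C)(C)C | intermediate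
28 | (1S,4R,7R,8S,10S)-1-(tert-butyldimethylsilyloxy)-13-noreudesm-5-en-12,8-olide (cis-fused lactone) | C1C(=O)O[C@H]2C[C@@]3(C)C(=C[C@@H]12)[C@H](C)CC[C@@H]3O[Si](C)(C)C(C)(C)C | intermediate
29 | 11′-(dimethylaminomethyl) derivative of 28, C11′ not assigned (Mannich base) | CN(C)CC1C(=O)O[C@H]2C[C@@]3(C)C(=C[C@@H]12)[C@H](C)CC[C@@H]3O[Si](C)(C)C(C)(C)C | intermediate
30 | trimethylammonium iodide of 29 (methiodide) | C[N+](C)(C)CC1C(=O)O[C@H]2C[C@@]3(C)C(=C[C@@H]12)[C@H](C)CC[C@@H]3O[Si](C)(C)C(C)(C)C.[I-] | intermediate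
31 | (1S,4R,7S,8S,10S)-1-(tert-butyldimethylsilyloxy)eudesma-5,11(13)-dien-12,8-olide | C=C1C(=O)O[C@H]2C[C@@]3(C)C(=C[C@@H]12)[C@H](C)CC[C@@H]3O[Si](C)(C)C(C)(C)C | intermediate
32 | C3 O-[N-(methoxycarbonyl)sulfamate] of 17 (sulfamate ester) | C=C1C(OS(=O)(=O)NC(=O)OC)CC2=C1C[C@H]3CC(=O)O[C@@H]3C[C@H]2C | intermediate
33 | (7S,8R,10R)-13-norguaia-1(5),2,4(15)-trien-12,8-olide (fulvene) | C=C1C=CC2=C1C[C@H]3CC(=O)O[C@@H]3C[C@H]2C | intermediate
34 | fulvene Diels–Alder adduct: C13′ on C5, C11′ on C3, C1=C2 alkene, exocyclic C4=C15, C12′ carbonyl exo | C1C(=O)O[C@@H]2C[C@@H](C)C3=C[C@H]4C(=C)[C@]3(C[C@@H]12)C[C@]45C(=O)O[C@H]6C[C@@]7(C)C(=C[C@H]65)[C@H](C)CC[C@@H]7O[Si](C)(C)C(C)(C)C | intermediate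
35 | exo-1,2-epoxide of 34 | C1C(=O)O[C@@H]2C[C@@H](C)[C@@]34O[C@H]4[C@H]4C(=C)[C@]3(C[C@@H]12)C[C@]45C(=O)O[C@H]6C[C@@]7(C)C(=C[C@H]65)[C@H](C)CC[C@@H]7O[Si](C)(C)C(C)(C)C | intermediate
36 | 1′-O-tert-butyldimethylsilyl-2-O-deacetyl-13-nor derivative of the target | C1C(=O)O[C@@H]2C[C@@H](C)[C@]34C[C@]5(C(=O)O[C@H]6C[C@@]7(C)C(=C[C@H]65)[C@H](C)CC[C@@H]7O[Si](C)(C)C(C)(C)C)[C@H](C(C)=C3C[C@@H]12)[C@@H]4O | intermediate
37 | 11-(dimethylaminomethyl) derivative of 36, C11 not assigned (Mannich base) | CN(C)CC1C(=O)O[C@@H]2C[C@@H](C)[C@]34C[C@]5(C(=O)O[C@H]6C[C@@]7(C)C(=C[C@H]65)[C@H](C)CC[C@@H]7O[Si](C)(C)C(C)(C)C)[C@H](C(C)=C3C[C@@H]12)[C@@H]4O | intermediate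
38 | trimethylammonium iodide of 37 (methiodide) | C[N+](C)(C)CC1C(=O)O[C@@H]2C[C@@H](C)[C@]34C[C@]5(C(=O)O[C@H]6C[C@@]7(C)C(=C[C@H]65)[C@H](C)CC[C@@H]7O[Si](C)(C)C(C)(C)C)[C@H](C(C)=C3C[C@@H]12)[C@@H]4O.[I-] | intermediate
39 | 1′-O-tert-butyldimethylsilyl-2-O-deacetyl derivative of the target | C=C1C(=O)O[C@@H]2C[C@@H](C)[C@]34C[C@]5(C(=O)O[C@H]6C[C@@]7(C)C(=C[C@H]65)[C@H](C)CC[C@@H]7O[Si](C)(C)C(C)(C)C)[C@H](C(C)=C3C[C@@H]12)[C@@H]4O | intermediate
40 | 1′-O-tert-butyldimethylsilyl ether of the target | C=C1C(=O)O[C@@H]2C[C@@H](C)[C@]34C[C@]5(C(=O)O[C@H]6C[C@@]7(C)C(=C[C@H]65)[C@H](C)CC[C@@H]7O[Si](C)(C)C(C)(C)C)[C@H](C(C)=C3C[C@@H]12)[C@@H]4OC(C)=O | intermediate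
41 | target | C=C1C(=O)O[C@@H]2C[C@@H](C)[C@]34C[C@]5(C(=O)O[C@H]6C[C@@]7(C)C(=C[C@H]65)[C@H](C)CC[C@@H]7O)[C@H](C(C)=C3C[C@@H]12)[C@@H]4OC(C)=O | target

**Count and risks**

Total step count: 28. Longest linear sequence: 18 steps (steps 1–12 and 23–28, from (R)-epichlorohydrin); the eudesmane branch (steps 13–22) joins at step 23.

Steps most likely to fail:

1. Step 25. The cation cascade may leave its intended path: epoxide opening without migration (hydride shift to a C2 ketone), proton loss from the allyl cation instead of hydride capture, or Lewis-acid loss of the silyl ether. The fallback sets out from 35 and comes back at 36 and separates rearrangement from reduction. Treatment of 35 with MgBr2·OEt2 in CH2Cl2 at −20 °C, the halide-terminated form of the rearrangement that hydrogen halides effect on norbornene exo-epoxides, should give the rearranged allylic bromide F1. Radical dehalogenation (Bu3SnH, AIBN, PhH, 80 °C), with hydrogen transfer to the primary terminus of the allyl radical, should then give 36.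

2. Step 23. Fulvene oligomerisation may outrun the cycloaddition, and facial, regio- or exo selectivity may be incomplete. The fallback sets out from 16 and comes back at 34 and replaces the fulvene by a 5,5-dialkoxycyclopentadiene, a more reactive diene that cannot isomerise. Ketalisation of 16 (MeOSiMe3, TMSOTf, CH2Cl2, −78 °C) should give the hydroxy dimethyl ketal F2. Burgess dehydration of F2 in the presence of 31 should form the cyclopentadienone dimethyl ketal F3 in the flask, which adds 31 to give the 7,7-dimethoxynorbornene adduct F4. Mild hydrolysis (PPTS, wet acetone, 50 °C) should give the norbornen-7-one F5, and Takai–Lombardo methylenation (Zn, CH2Br2, TiCl4) should return 34.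

3. Step 10. Acid-induced polymerisation of the vinyl ketone, formation of the wrong alkene isomer, or epimerisation of C10 through a dienol may erode the Nazarov step. The fallback sets out from 13 and comes back at 15 and builds the cyclopentenone under neutral gold catalysis. Sonogashira coupling of 13 with prop-2-yn-1-yl acetate (Pd(PPh3)4, CuI, Et3N, THF) should give the enynyl acetate F6. Ph3PAuCl/AgSbF6 in wet CH2Cl2 should trigger the 3,3-acyloxy shift and Nazarov closure to the cyclopentadienyl acetate F7, hydrolysed in the flask to the cis-fused cyclopent-2-enone F8. Brief treatment with DBU or RhCl3·3H2O should move the alkene into the ring fusion to give 15.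

Further compounds
F1 | step 25 | 15-bromo-1′-O-tert-butyldimethylsilyl-2-O-deacetyl-13-nor derivative of the target | C1C(=O)O[C@@H]2C[C@@H](C)[C@]34C[C@]5(C(=O)O[C@H]6C[C@@]7(C)C(=C[C@H]65)[C@H](C)CC[C@@H]7O[Si](C)(C)C(C)(C)C)[C@H](C(CBr)=C3C[C@@H]12)[C@@H]4O
F2 | step 23 | (7S,8R,10R)-3-hydroxy-4,4-dimethoxy-13,15-dinorguai-1(5)-en-12,8-olide | OC1CC2=C(C1(OC)OC)C[C@H]3CC(=O)O[C@@H]3C[C@H]2C
F3 | step 23 | (7S,8R,10R)-4,4-dimethoxy-13,15-dinorguaia-1(5),2-dien-12,8-olide | C1=CC2=C(C1(OC)OC)C[C@H]3CC(=O)O[C@@H]3C[C@H]2C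
F4 | step 23 | 7,7-dimethoxynorbornene analogue of 34 (C4 as dimethyl ketal) | C1C(=O)O[C@@H]2C[C@@H](C)C3=C[C@H]4C(OC)(OC)[C@]3(C[C@@H]12)C[C@]45C(=O)O[C@H]6C[C@@]7(C)C(=C[C@H]65)[C@H](C)CC[C@@H]7O[Si](C)(C)C(C)(C)C
F5 | step 23 | norbornen-7-one analogue of 34 (C4 ketone) | C1C(=O)O[C@@H]2C[C@@H](C)C3=C[C@H]4C(=O)[C@]3(C[C@@H]12)C[C@]45C(=O)O[C@H]6C[C@@]7(C)C(=C[C@H]65)[C@H](C)CC[C@@H]7O[Si](C)(C)C(C)(C)C
F6 | step 10 | 3-[(3aS,7R,8aR)-7-methyl-2-oxo-3,3a,4,7,8,8a-hexahydro-2H-cyclohepta[b]furan-5-yl]prop-2-yn-1-yl acetate | CC(=O)OCC#CC1=C[C@H](C)C[C@H]2OC(=O)C[C@@H]2C1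
F7 | step 10 | (7S,8R,10R)-4-acetoxy-13,15-dinorguaia-2,4-dien-12,8-olide, C1 not assigned | CC(=O)OC1=C2C[C@H]3CC(=O)O[C@@H]3C[C@@H](C)C2C=C1
F8 | step 10 | (7S,8R,10R)-4-oxo-13,15-dinorguai-2-en-12,8-olide, cis ring fusion with C1 and C5 not assigned | O=C1C=CC2C1C[C@H]3CC(=O)O[C@@H]3C[C@H]2C
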